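## Retrosynthetic overview

1. C4–C1′ (broken first, made last): the naphthalene is attached by Friedel–Crafts capture of a chroman-derived ortho-quinone methide, anti to the C2 methyl group, which gives the 2,4-trans product.
2. O1–C2 (key disconnection): one of the two equivalent resorcinol OH groups adds enantioselectively, in the Markovnikov sense, to a terminal alkene. This closes the pyran ring and sets C2.
3. C3–C4: Barbier allylation of 2,6-dihydroxybenzaldehyde.
4. Ring order: both aromatic systems are bought. Only the pyran ring is built (step 2), and no protecting groups are used.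

Assumption: 1 and 6 are taken as catalogue chemicals, and the ligand enantiomer that gives (2R) in step 2 is chosen by trial.

## Route

Step 1
Reactants: 1 2,6-dihydroxybenzaldehyde; 2 allyl bromide
Product: 4 rac-2-(1-hydroxybut-3-en-1-yl)benzene-1,3-diol, via allylzinc bromide 3 (not isolated)
Conditions: Zn dust (1.5 equiv), 2 (1.4 equiv), THF/sat. aq NH4Cl 1:1, 0 °C → rt, 1 h; extraction at pH 6–7, used crude
Reagents that add atoms: none
Why: In an aqueous Barbier allylation the allylzinc adds to the aldehyde faster than it is protonated and free phenols are tolerated; the new carbinol centre is racemic, which does not matter because step 3 erases it.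

Step 2
Reactants: 4 rac-2-(1-hydroxybut-3-en-1-yl)benzene-1,3-diol
Product: 5 (2R)-2-methyl-3,4-dihydro-2H-chromene-4,5-diol (mixture of C4 epimers)
Conditions: [trans-N,N'-bis(3,5-di-tert-butylsalicylidene)-1,2-cyclohexanediaminato]cobalt (C36H52CoN2O2, 5 mol %; one enantiomer, of the sense that gives the 2R chroman), 1-fluoro-2,4,6-trimethylpyridinium triflate (1.3 equiv), PhSiH3 (1.3 equiv), 2,4,6-collidine (0.3 equiv), PhCF3/CH2Cl2 1:1, −20 °C, Ar, 24 h
Reagents that add atoms: none
Why: Proposed new method: enantioselective cobalt-hydride MHAT/radical-polar-crossover hydroalkoxylation with a phenol as nucleophile and a six-membered chroman ring as product; the divalent cobalt salen complex is oxidised by the N-fluoropyridinium salt and takes hydride from PhSiH3 to give a trivalent cobalt hydride, which transfers H• to the terminal CH2 (Markovnikov); the secondary C2 radical is caught by divalent cobalt, the alkylcobalt is oxidised to the tetravalent state, and one of the two equivalent resorcinol OH groups displaces cobalt from the back side (6-exo, SN2-like) to form O1–C2; the two diastereomeric alkylcobalt species interconvert by homolysis and the chiral salen pocket lets only one be displaced fast, which sets C2 as R for both enantiomers of 4, whose small carbinol OH lies outside the pocket and is erased in step 3; the collidinium buffer is too weak an acid to ionise the benzylic alcohol; closest known reaction type: cobalt-salen MHAT hydroalkoxylation of unactivated alkenes, known in racemic form for phenols and in enantioselective form only for aliphatic alkenols closing to 2-methyltetrahydrofurans.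

Step 3
Reactants: 5 (2R)-2-methyl-3,4-dihydro-2H-chromene-4,5-diol; 6 1,8-dimethoxynaphthalene
Product: 8 cladonaphchrom A = (2R,4S)-4-(4,5-dimethoxynaphthalen-1-yl)-2-methyl-3,4-dihydro-2H-chromen-5-ol, via ortho-quinone methide 7 (not isolated)
Conditions: 6 (3.0 equiv), TsOH·H2O (5 mol %), CH2Cl2/MeCN 4:1, −20 → 0 °C, 5 added over 2 h; excess 6 recovered
Reagents that add atoms: none
Why: In this dehydrative Friedel–Crafts alkylation both C4 epimers of 5 ionise to the same cation/ortho-quinone methide stabilised by O1 and the 5-oxygen, and C4 of 6 (para to OMe) attacks pseudo-axially on the face away from the pseudo-equatorial 2-methyl group to give the 2,4-trans (4S) product, which peri strain with the 5-OH also favours thermodynamically.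

## Compound list

1 | 2,6-dihydroxybenzaldehyde | O=Cc1c(O)cccc1O | starting material
2 | allyl bromide | C=CCBr | starting material
3 | allylzinc bromide | C=CC[Zn]Br | intermediate
4 | rac-2-(1-hydroxybut-3-en-1-yl)benzene-1,3-diol | C=CCC(O)c1c(O)cccc1O | intermediate
5 | (2R)-2-methyl-3,4-dihydro-2H-chromene-4,5-diol, C4 epimer mixture | C[C@@H]1CC(O)c2c(O)cccc2O1 | intermediate
6 | 1,8-dimethoxynaphthalene | COc1cccc2cccc(OC)c12 | starting material
7 | (2R)-2-methyl-2,3-dihydro-5H-chromen-5-one (ortho-quinone methide, C4=C4a) | C[C@@H]1CC=C2C(=O)C=CC=C2O1 | intermediate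
8 | cladonaphchrom A, (2R,4S)-4-(4,5-dimethoxynaphthalen-1-yl)-2-methyl-3,4-dihydro-2H-chromen-5-ol (2,4-trans) | COc1cccc2c([C@@H]3C[C@@H](C)Oc4cccc(O)c43)ccc(OC)c12 | target

## Step count and risks

Total step count: 3. Longest linear sequence: 3.

**Step 2 (the new step, highest risk).**
- Failure modes:
  - low ee for a phenol nucleophile and a six-membered ring;
  - different response of the two enantiomers of 4 to the catalyst;
  - oxidation of the resorcinol by the N–F salt;
  - simple alkene reduction or isomerisation.
- Fallback (known chemistry), from 4 back to 5: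
  - Oxidise 4 with activated MnO2 in CH2Cl2 to 1-(2,6-dihydroxyphenyl)but-3-en-1-one F3.
  - Stir F3 with Et3N. The alkene moves into conjugation and the phenol closes by 6-endo oxa-Michael addition to racemic 5-hydroxy-2-methylchroman-4-one F4.
  - Carry out a dynamic kinetic resolution of F4 by asymmetric transfer hydrogenation: RuCl[(S,S)-TsDPEN](p-cymene) (2 mol %), HCO2H/DBU, MeCN, 40 °C.
  - C2 racemises by retro-oxa-Michael/oxa-Michael while only the (2R) ketone is reduced. This gives (2R,4S)-2-methyl-3,4-dihydro-2H-chromene-4,5-diol F5, the cis epimer of 5, which enters step 3 unchanged.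

**Step 3.**
- Failure modes:
  - self-condensation of 5 through its own activated C6/C8 positions;
  - loss of a proton from 7 to give 2-methyl-2H-chromen-5-ol, which costs yield and, if it re-enters through acid, costs ee;
  - some attack at C2 of 6.
- Fallback, from 5 and 6 back to 8; the nucleophile is changed from a free arene under acid to a boron-delivered aryl group:
  - Brominate 6 with NBS in MeCN to 4-bromo-1,8-dimethoxynaphthalene F6.
  - Convert F6 with n-BuLi, then B(OiPr)3, then aqueous acid into (4,5-dimethoxynaphthalen-1-yl)boronic acid F7.
  - Warm F7 (1.5 equiv) with 5, 3,3′-dibromo-BINOL (10 mol %) and 4 Å sieves in toluene.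
  - The boronic acid esterifies the C4 and C5 hydroxyls and the cyclic boronate opens to 7 held on boron. The aryl group then migrates to C4 on the face away from the methyl group. This is the known biphenol-catalysed conjugate addition of aryl boronates to ortho-quinone methides.

**Step 1.**
- Failure modes:
  - sluggish addition to the strongly hydrogen-bonded aldehyde;
  - loss of the labile benzylic alcohol 4 through ortho-quinone methide formation in the zinc-salt medium.
- Fallback, from 1 back to 4; a protecting-group detour in anhydrous medium:
  - Silylate 1 (TBSCl, imidazole, DMF) to 2,6-bis(tert-butyldimethylsilyloxy)benzaldehyde F1.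
  - Add CH2=CHCH2MgBr in THF at −78 °C to give 1-[2,6-bis(tert-butyldimethylsilyloxy)phenyl]but-3-en-1-ol F2.
  - Remove both silyl groups with Bu4NF buffered with AcOH at 0 °C to give 4.

## Further compounds

F1 | step 1 | 2,6-bis(tert-butyldimethylsilyloxy)benzaldehyde | CC(C)(C)[Si](C)(C)Oc1cccc(O[Si](C)(C)C(C)(C)C)c1C=O
F2 | step 1 | rac-1-[2,6-bis(tert-butyldimethylsilyloxy)phenyl]but-3-en-1-ol | C=CCC(O)c1c(O[Si](C)(C)C(C)(C)C)cccc1O[Si](C)(C)C(C)(C)C
F3 | step 2 | 1-(2,6-dihydroxyphenyl)but-3-en-1-one | C=CCC(=O)c1c(O)cccc1O
F4 | step 2 | rac-5-hydroxy-2-methylchroman-4-one | CC1CC(=O)c2c(O)cccc2O1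
F5 | step 2 | (2R,4S)-2-methyl-3,4-dihydro-2H-chromene-4,5-diol (cis) | C[C@@H]1C[C@H](O)c2c(O)cccc2O1
F6 | step 3 | 4-bromo-1,8-dimethoxynaphthalene | COc1cccc2c(Br)ccc(OC)c12
F7 | step 3 | (4,5-dimethoxynaphthalen-1-yl)boronic acid | COc1cccc2c(B(O)O)ccc(OC)c12
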